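The time of reading is the thing to hold against the catalyst here: how many rounds fit into it?

    substrate + free catalyst ⇌ catalyst intermediate A (K1 = 6.6 M⁻¹, k1 = 180 M⁻¹ s⁻¹, Ea1 = 49.0 kJ mol⁻¹, ΔH1 = −31.0 kJ mol⁻¹)
    catalyst intermediate A → catalyst intermediate B (k2 = 0.94 s⁻¹, Ea2 = 75.0 kJ mol⁻¹)
    catalyst intermediate B → free catalyst + target (k3 = 0.22 s⁻¹, Ea3 = 66.0 kJ mol⁻¹)
    substrate + target → side product (k4 = 0.021 M⁻¹ s⁻¹, Ea4 = 69.0 kJ mol⁻¹)
    catalyst intermediate A → spent catalyst (k5 = 0.0051 s⁻¹, Ea5 = 81.0 kJ mol⁻¹)
    (constants at 25 °C)

| setting | Monday's | Saturday's | Wednesday's |
|---|---|---|---|
| substrate | 0.10 M | 0.10 M | 0.10 M |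
| free catalyst | 2.2 mM | 2.2 mM | 2.2 mM |
| temperature | −5 °C | 55 °C | 25 °C |
| time | 10 min | 10 min | 10 min |

- percent here means substrate units held: one side product counts as two
- all constants are for 25 °C and move with temperature by the activation energies and enthalpies

- the best flask by amount of target, in percent of the substrate charged; "all alike" if 1.5 percentage points covers them all (Monday's / Saturday's / Wednesday's / all alike)
- amount of target at the end, in percent of the substrate charged, Monday's
- amount of target at the end, in percent of the substrate charged, Saturday's
- amount of target at the end, in percent of the substrate charged, Wednesday's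

Monday's and Wednesday's flasks look nearly the same, one charge at two temperatures, so I count turnovers. To convert the charged substrate, each catalyst must go round 45.5 times, the substrate charged over the catalyst charged.

At −5 °C in Monday's flask, binding starts with 2.67 parts of catalyst intermediate A to one of free catalyst, so I let the catalyst work as saturated. Catalyst intermediate A then moves on at 0.0319 s⁻¹ and catalyst intermediate B releases target at 0.0112 s⁻¹, which gives 121 s. This is the round time, the lifetime of catalyst intermediate A plus that of catalyst intermediate B in their forward steps, which a saturated catalyst spends on one turnover.

Monday's 10 min therefore allows 4.97 turnovers, fewer than the 45.5 required, and that is 10.9% of the substrate. I expect Monday's target a little under this figure, with substrate still standing.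

Wednesday's round time is 5.61 s, which allows 107 turnovers. Binding in Wednesday's flask starts at 0.660 parts of catalyst intermediate A to one of free catalyst, so that flask does not start saturated and the count runs high for it. The round time also does not count the loss to side product. Saturday's flask has a round time of 0.465 s, so my reckoning stops short of ranking Wednesday's against Saturday's.

The forecast goes further. It names Wednesday's as best, with 9% for Monday's, 62.5% for Saturday's and 72% for Wednesday's, holding that “Saturday's finishes early but the higher-barrier side reaction takes much more of the target than the catalytic route can outrun”. Its Monday's figure lies under my allowance.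

The simulation gives Wednesday's as best, with 9.05% for Monday's, 61.9% for Saturday's and 73.1% for Wednesday's.

In Monday's flask at 4.19 min, catalyst intermediate B has a longer half-life in its step, 1.0 min, than catalyst intermediate A has in its step, 0.36 min. At the end of Monday's flask, catalyst intermediate B, the resting state, holds 65.2% of the catalyst, against 22.8% in catalyst intermediate A, 10.0% free and 2.01% spent. Monday's target stands at 82.8% of what the round time allowed. Read at 15 min, the same flask is allowed 16.4% by the round time, or 13.6% at that share, and the computed reading is 13.6%.

The constants were drawn at random within sensible limits; the rest is arithmetic.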